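Numbering: C1 carries the exocyclic CH2, C2 and C6 are the fusion carbons, C3–C5 complete cyclopentane ring A, C7–C9 complete cyclohexane ring B, and C1' is the side-chain carbinol. β is the face of H6, so O3, O4, C1' and the C7 branch are β, while H2, O8 and O9 are α.
Cuts: first the five ester C–O bonds. Then C1=CH2 goes back to C1=O, the 8α,9α-diol to a C8=C9 enone, and the oxirane CH2 to a C7 acetyl group. Then C2–C6 and C7–C8 are cut together, and the open chain is cut at C2–C3, C6=C7, C5–C6 and C4=C5.
Enabling feature: in ring B the sp2 carbon C1 lies 1,4 to the C7 branch, the C2–C6 fusion is trans with H6/H7 trans, and O3 sits cis to C1 on ring A. This is the imprint of an (E)-C6=C7 enone tied by C3–C4–C5 to the C2 end of a C8=C9–C1(OSi)=C2 diene, whose C1 oxygen and O3 can share one silicon atom.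
Forward: the chain C1'–C5–C4–C3 grows on a lactate-derived butenolide, cross-metathesis adds C7 and the acetyl group, and an aldol addition adds C2–C1–C9–C8. Rings A and B then close in one cycloaddition, followed by the oxirane, the C8/C9 diol, the C1 methylene and finally the esters.
Stereochemistry: C1' comes from (S)-lactate, and C5 and C4 from anti additions on the five-membered lactone. C3 comes from a Felkin–Anh aldol, and C2, C6 and C7 from the cycloaddition. The oxirane carbon comes from a Felkin–Anh ylide addition, C8 and C9 from osmylation anti to the C7 branch, and the acyl stereocentres and the E-alkene from the purchased acids.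
Key step: step 13

Assumption: (R)-2-methylbutanoic acid and (E)-3-methylpent-2-enoic acid are taken as purchasable single isomers, so their stereochemistry enters unchanged with the acyl groups.

Step 1
Reactants: 1 ethyl (S)-lactate
Product: 2 ethyl (S)-2-(tert-butyldimethylsilyloxy)propanoate
Conditions: TBSCl, imidazole, DMF, 0 °C → rt
Reagents that add atoms: tert-butyldimethylsilyl chloride, CC(C)(C)[Si](C)(C)Cl
Why: Imidazole-promoted silyl ether formation on a secondary alcohol, which does not touch the stereocentre that becomes C1'.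

Step 2
Reactants: 2 ethyl (S)-2-(tert-butyldimethylsilyloxy)propanoate
Product: 3 (S)-2-(tert-butyldimethylsilyloxy)propanal
Conditions: iBu2AlH, CH2Cl2, −78 °C; Rochelle salt work-up
Reagents that add atoms: none
Why: Partial ester reduction, in which the aluminium hemiacetal persists at −78 °C and releases the configurationally stable α-silyloxy aldehyde only on work-up.

Step 3
Reactants: 3 (S)-2-(tert-butyldimethylsilyloxy)propanal; 4 methyl bis(2,2,2-trifluoroethyl)phosphonoacetate
Product: 5 methyl (S,Z)-4-(tert-butyldimethylsilyloxy)pent-2-enoate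
Conditions: KN(SiMe3)2, 18-crown-6, THF, −78 °C
Reagents that add atoms: methyl bis(2,2,2-trifluoroethyl)phosphonoacetate 4, COC(=O)CP(=O)(OCC(F)(F)F)OCC(F)(F)F
Why: Still–Gennari olefination, whose fast and irreversible elimination from the kinetic adduct gives the Z-enoate (C4=C5) needed for ring closure, at a temperature at which the α-stereocentre does not epimerise.

Step 4
Reactants: 5 methyl (S,Z)-4-(tert-butyldimethylsilyloxy)pent-2-enoate
Product: 6 (S)-5-methylfuran-2(5H)-one
Conditions: 2 M HCl, THF, rt
Reagents that add atoms: none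
Why: Acidic desilylation followed by spontaneous lactonisation of the Z-γ-hydroxy enoate, in which the C1'–O bond is never broken, so the configuration is retained.

Step 5
Reactants: 6 (S)-5-methylfuran-2(5H)-one; 7 vinylmagnesium bromide
Product: 8 (4S,5S)-5-methyl-4-vinyldihydrofuran-2(3H)-one (vinyl trans to methyl)
Conditions: CH2=CHMgBr (2.2 equiv), CuBr·SMe2 (1.1 equiv), THF, −78 → −40 °C; aq. NH4Cl
Reagents that add atoms: vinylmagnesium bromide 7, C=C[Mg]Br
Why: Conjugate addition of a vinyl homocuprate to a butenolide, which takes place anti to the substituent on the adjacent ring carbon, so the vinyl group enters trans to the C1' methyl group and sets C5.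

Step 6
Reactants: 8 (4S,5S)-5-methyl-4-vinyldihydrofuran-2(3H)-one
Product: 9 (3R,4R,5S)-3-hydroxy-5-methyl-4-vinyldihydrofuran-2(3H)-one (OH trans to vinyl; vinyl trans to methyl)
Conditions: NaN(SiMe3)2, THF, −78 °C; then 2-(benzenesulfonyl)-3-phenyloxaziridine, −78 °C
Reagents that add atoms: 2-(benzenesulfonyl)-3-phenyloxaziridine, O=S(=O)(c1ccccc1)N1OC1c1ccccc1
Why: Davis oxidation of the sodium lactone enolate, in which oxygen is delivered to the enolate face anti to the neighbouring C5 vinyl group and so sets C4 in the relationship to C5 that the target needs.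

Step 7
Reactants: 9 (3R,4R,5S)-3-hydroxy-5-methyl-4-vinyldihydrofuran-2(3H)-one
Product: 10 (2R,3S)-2-hydroxy-3-[(1S)-1-hydroxyethyl]-N-methoxy-N-methylpent-4-enamide
Conditions: MeNH(OMe)·HCl, AlMe3, CH2Cl2, 0 °C → rt
Reagents that add atoms: N,O-dimethylhydroxylamine hydrochloride, CNOC.Cl
Why: Aluminium-amide aminolysis of a lactone to the Weinreb amide, which breaks only the acyl C3–O bond, so C4, C5 and C1' keep their configuration while O1' is set free.

Step 8
Reactants: 10 (2R,3S)-2-hydroxy-3-[(1S)-1-hydroxyethyl]-N-methoxy-N-methylpent-4-enamide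
Product: 11 (4R,5S,6S)-2,2-di-tert-butyl-N-methoxy-N,6-dimethyl-5-vinyl-1,3,2-dioxasilinane-4-carboxamide
Conditions: tBu2Si(OTf)2, 2,6-lutidine, CH2Cl2, 0 °C
Reagents that add atoms: di-tert-butylsilyl bis(trifluoromethanesulfonate), CC(C)(C)[Si](OS(=O)(=O)C(F)(F)F)(OS(=O)(=O)C(F)(F)F)C(C)(C)C
Why: Silylene protection of a 1,3-diol (O4/O1') with a silyl bis(triflate) and a hindered pyridine base, fast enough under non-acidic conditions to outrun relactonisation, removable later by fluoride, and useful because its ring holds the C3 and C6 arms cis and gauche.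

Step 9
Reactants: 11 silylene-protected Weinreb amide
Product: 12 (4R,5S,6S)-2,2-di-tert-butyl-6-methyl-5-vinyl-1,3,2-dioxasilinane-4-carbaldehyde
Conditions: iBu2AlH, THF, −78 °C; Rochelle salt work-up
Reagents that add atoms: none
Why: Weinreb amide reduction, in which the chelated aluminium hemiaminal survives until work-up and so stops at the C3 aldehyde, the silylene and the alkene being inert at this temperature.

Step 10
Reactants: 12 vinyl aldehyde; 13 methyl vinyl ketone
Product: 14 (4R,5S,6S)-2,2-di-tert-butyl-6-methyl-5-[(E)-3-oxobut-1-enyl]-1,3,2-dioxasilinane-4-carbaldehyde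
Conditions: methyl vinyl ketone (5 equiv), second-generation Hoveyda–Grubbs catalyst (5 mol %), CH2Cl2, 40 °C
Reagents that add atoms: methyl vinyl ketone 13, C=CC(C)=O
Why: Olefin cross-metathesis of a terminal alkene with an electron-poor partner, which is E-selective and tolerates the aldehyde, and which is run while the substrate holds a single terminal alkene so that ring-closing metathesis with the later vinyl ketone cannot intervene.

Step 11
Reactants: 14 enone aldehyde; 15 2-(trimethylsilyloxy)buta-1,3-diene
Product: 16 (5S)-5-[(4R,5S,6S)-2,2-di-tert-butyl-6-methyl-5-[(E)-3-oxobut-1-enyl]-1,3,2-dioxasilinan-4-yl]-5-hydroxypent-1-en-3-one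
Conditions: BF3·OEt2 (1.1 equiv), CH2Cl2, −78 °C; aq. NaHCO3
Reagents that add atoms: 2-(trimethylsilyloxy)buta-1,3-diene 15, C=CC(=C)O[Si](C)(C)C
Why: Mukaiyama aldol addition under monodentate BF3 activation, which follows the polar Felkin–Anh model (attack on C3 anti to the C4–O4 bond with C5 beside the carbonyl oxygen) and so should give the 3,4-anti diol pattern of the target, the aldehyde reacting far faster than the enone at −78 °C.

Step 12
Reactants: 16 β-hydroxy vinyl ketone
Product: 17 bridged silyloxydiene enone: (6S)-6-[(4R,5S,6S)-2,2-di-tert-butyl-6-methyl-5-[(E)-3-oxobut-1-enyl]-1,3,2-dioxasilinan-4-yl]-2,2-diisopropyl-4-vinyl-6H-1,3,2-dioxasiline (O3 and the C1 enol oxygen on one Si(iPr)2; C1=C2 Z by ring constraint)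
Conditions: iPr2Si(OTf)2 (1.05 equiv), Et3N (4 equiv), CH2Cl2, −78 → 0 °C; filtration through Et3N-deactivated silica
Reagents that add atoms: diisopropylsilyl bis(trifluoromethanesulfonate), CC(C)[Si](OS(=O)(=O)C(F)(F)F)(OS(=O)(=O)C(F)(F)F)C(C)C
Why: Silyl ether formation at O3 followed by intramolecular soft enolisation (enol silylation with a silyl triflate and a tertiary amine), in which proximity selects the C1 ketone over the methyl enone, C2 is the only acidic position, the six-membered ring can hold only the Z enol ether (C3 outside on the diene), and the C3–O3 bond lies near the nodal plane of the enol ether so that β-elimination has no orbital overlap.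

Step 13
Reactants: 17 bridged silyloxydiene enone
Product: 18 trans-hydrindene cycloadduct (H2α, H6β; C1=C9 enol ether whose oxygen and 3β-O share Si(iPr)2; 4β-O and 1'-O share Si(tBu)2; 7β equatorial acetyl; 1'S)
Conditions: toluene (0.01 M), BHT (5 mol %), 110 °C, sealed base-washed tube
Reagents that add atoms: none
Why: A pericyclic, asynchronous [4+2] addition that is suprafacial on both partners joins the nucleophilic enol-ether terminus C2 to the enone β-carbon C6 and C8 to C7, so the polarity is matched and C1(OSi) ends 1,4 to C7; the closest known class is the type 1 intramolecular Diels–Alder reaction of 1,3,8-nonatrienes with a 2-silyloxydiene and a terminally activated E-dienophile, which gives trans-hydrindenes. Ring A closes as a five-membered carbocycle when the three-atom tether C3–C4–C5 brings C6 onto C2, and ring B is the new cyclohexene completed by C7–C8, with the C1=C9 silyl enol ether left in it as a masked ketone. C2 is controlled by C3, because the dioxasiline ring keeps O3 in the diene plane and holds the C1=C2–C3–C4 dihedral angle near 105–135°, so the tether reaches one diene face only and O3 ends cis to C1 (H2α), whereas two separate silyl ethers would turn H3 into that plane to relieve A(1,3) strain and would give the opposite C2/C3 relationship. C6 follows from the transition state with endo acetyl and anti tether, which the same dihedral angle favours and which keeps the C5 branch trans to C7 on ring A (the cis-fused alternative would crowd C1, O3, O4, C1' and C7 onto one face), so the fusion is trans (H6β). C7 follows from the E geometry of the dienophile, which is carried over unchanged (H6/H7 trans, acetyl equatorial). The step needs diene-face, endo/exo and orientational selectivity, secured in turn by the silylene bridge at C3, by the C5 stereocentre held in the cis-disubstituted dioxasilinane together with secondary overlap of the acetyl group, and by the tether length.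

Step 14
Reactants: 18 trans-hydrindene cycloadduct
Product: 19 cycloadduct with the 7β-acetyl group converted into a 7β-[(S)-2-methyloxiran-2-yl] group
Conditions: Me3SI, KN(SiMe3)2, THF, −10 → 0 °C
Reagents that add atoms: trimethylsulfonium iodide, C[S+](C)C.[I-]
Why: Corey–Chaykovsky epoxidation under kinetic Felkin–Anh control, in which the ylide attacks the acetyl carbonyl anti to the branched C6 and past H7 while C8 is still an unsubstituted CH2 (the situation of 20-oxo steroids), which should set the (S)-oxirane carbon, C1 being masked as the silyl enol ether at this stage.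

Step 15
Reactants: 19 oxiranyl cycloadduct
Product: 21 3β-hydroxy enone (C1 ketone; C8=C9; oxirane and 4,1'-O-silylene kept), via acetoxysilyl enone 20 (not isolated)
Conditions: Pd(OAc)2 (1.1 equiv), MeCN, rt → 40 °C; Celite filtration; then Bu4NF/AcOH (1:1, 2.2 equiv), THF, 0 °C
Reagents that add atoms: palladium diacetate, CC(=O)O[Pd]OC(C)=O (one acetate sits on silicon in 20 and is gone in 21)
Why: Saegusa–Ito oxidation, in which palladium replaces silicon on the C1/C9 enolate and β-hydride elimination of H8 gives the C8=C9 enone regiospecifically, after which buffered fluoride cleaves the less hindered diisopropyl(acetoxy)silyl ether at O3 while the di-tert-butylsilylene and the oxirane stay intact.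

Step 16
Reactants: 21 3β-hydroxy enone
Product: 22 3β,8α,9α-trihydroxy ketone (O8 equatorial, O9 axial)
Conditions: OsO4 (5 mol %), N-methylmorpholine N-oxide (2 equiv), acetone–H2O 4:1, 0 °C → rt
Reagents that add atoms: OsO4 (catalytic oxygen carrier), O=[Os](=O)(=O)=O; N-methylmorpholine N-oxide, C[N+]1([O-])CCOCC1; water, O
Why: Upjohn dihydroxylation, a suprafacial addition of OsO4 that should reach C8=C9 from the α face, anti to the pseudo-equatorial oxiranyl group on the allylic carbon C7, and so sets C8 and C9 together as the cis-diol.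

Step 17
Reactants: 22 trihydroxy ketone
Product: 23 3β,8α,9α-tris(trimethylsilyloxy) ketone
Conditions: TMSCl, imidazole, CH2Cl2, 0 °C → rt
Reagents that add atoms: trimethylsilyl chloride, C[Si](C)(C)Cl
Why: Silyl ether formation with a silyl chloride and imidazole, chosen because it masks the three protic groups for the titanium reagent without the triflates or Lewis acids that would ionise the 2,2-disubstituted oxirane.

Step 18
Reactants: 23 tris(trimethylsilyloxy) ketone
Product: 25 C1-methylene 3β,8α,9α-triol (oxirane and 4,1'-O-silylene kept), via tris-TMS exomethylene compound 24 (not isolated)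
Conditions: Cp2TiMe2 (3 equiv), toluene, 70 °C, dark; then K2CO3 (0.2 equiv), MeOH, 0 °C
Reagents that add atoms: dimethyltitanocene, [CH3-].[CH3-].[Ti+4].c1cc[cH-]c1.c1cc[cH-]c1
Why: Petasis methylenation through Cp2Ti=CH2 and an oxatitanacyclobutane, which is non-basic (so C2, C9 and the β-silyloxy groups are safe) and free of aluminium and halide Lewis acids (so the oxirane should survive), followed by carbonate-catalysed methanolysis, which removes only the trimethylsilyl ethers.

Step 19
Reactants: 25 C1-methylene triol; 26 (R)-2-methylbutanoic acid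
Product: 29 3β-O-[(R)-2-methylbutanoyl] 8α,9α-diol, via phenylboronate 27 (not isolated), via acylated phenylboronate 28 (not isolated)
Conditions: PhB(OH)2 (1.05 equiv), 4 Å MS, CH2Cl2, rt; then 26, DCC, DMAP, rt; then pinacol, rt
Reagents that add atoms: (R)-2-methylbutanoic acid 26, OC(=O)[C@H](C)CC; phenylboronic acid, OB(O)c1ccccc1 (held only in 27 and 28)
Why: Transient boronate masking of a cis-1,2-diol, as practised on carbohydrates, leaves O3–H as the only free hydroxyl for a Steglich esterification, and transesterification with pinacol then releases the 8,9-diol under neutral conditions.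

Step 20
Reactants: 29 3-ester 8,9-diol; 26 (R)-2-methylbutanoic acid
Product: 30 3β,8α-bis-O-[(R)-2-methylbutanoyl] 9α-ol
Conditions: 26 (1.1 equiv), DCC, DMAP (10 mol %), CH2Cl2, −20 → 0 °C
Reagents that add atoms: (R)-2-methylbutanoic acid 26, OC(=O)[C@H](C)CC
Why: Kinetically regioselective Steglich esterification of a cis-diol, in which the equatorial O8–H should react ahead of the axial O9–H, which faces the syn-axial H2 and H7, while migration from the equatorial to the axial oxygen is uphill.

Step 21
Reactants: 30 3,8-diester 9-ol; 31 (E)-3-methylpent-2-enoic acid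
Product: 32 3,8,9-triester still carrying the 4,1'-O-di-tert-butylsilylene
Conditions: 31 (3 equiv), DCC, DMAP (20 mol %), CH2Cl2, rt
Reagents that add atoms: (E)-3-methylpent-2-enoic acid 31, OC(=O)/C=C(\C)CC
Why: Steglich esterification of the single remaining (axial, allylic) hydroxyl, run with catalytic DMAP and no added amine base so that γ-deprotonation of the activated acid, and with it loss of the E geometry, stays slow.

Step 22
Reactants: 32 silylene-protected triester
Product: 33 3,8,9-triester 4β,1'-diol
Conditions: HF·pyridine, pyridine, THF, 0 °C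
Reagents that add atoms: none
Why: Fluoride cleavage of a di-tert-butylsilylene with pyridine-buffered HF·pyridine, a weakly acidic and non-aqueous medium in which acyl migration is slow and which epoxides with a fully substituted carbon are known to tolerate.

Step 23
Reactants: 33 triester diol
Product: 34 CNP0193288.1 (target)
Conditions: Ac2O, pyridine, DMAP (cat.), CH2Cl2, 0 °C → rt
Reagents that add atoms: acetic anhydride, CC(=O)OC(C)=O
Why: DMAP-catalysed acetylation of the two remaining secondary hydroxyls (O4 and O1'), which is faster than acyl migration and touches no stereocentre.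

Compound list
1 | ethyl (S)-lactate | CCOC(=O)[C@H](C)O | starting material
2 | ethyl (S)-2-(tert-butyldimethylsilyloxy)propanoate | CCOC(=O)[C@H](C)O[Si](C)(C)C(C)(C)C | intermediate
3 | (S)-2-(tert-butyldimethylsilyloxy)propanal | O=C[C@H](C)O[Si](C)(C)C(C)(C)C | intermediate
4 | methyl bis(2,2,2-trifluoroethyl)phosphonoacetate | COC(=O)CP(=O)(OCC(F)(F)F)OCC(F)(F)F | starting material
5 | methyl (S,Z)-4-(tert-butyldimethylsilyloxy)pent-2-enoate | COC(=O)/C=C\[C@H](C)O[Si](C)(C)C(C)(C)C | intermediate
6 | (S)-5-methylfuran-2(5H)-one | O=C1C=C[C@H](C)O1 | intermediate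
7 | vinylmagnesium bromide | C=C[Mg]Br | starting material
8 | (4S,5S)-5-methyl-4-vinyldihydrofuran-2(3H)-one | O=C1C[C@H]([C@H](C)O1)C=C | intermediate
9 | (3R,4R,5S)-3-hydroxy-5-methyl-4-vinyldihydrofuran-2(3H)-one | O=C1[C@H](O)[C@H]([C@H](C)O1)C=C | intermediate
10 | (2R,3S)-2-hydroxy-3-[(1S)-1-hydroxyethyl]-N-methoxy-N-methylpent-4-enamide | CON(C)C(=O)[C@H](O)[C@H]([C@H](C)O)C=C | intermediate
11 | (4R,5S,6S)-2,2-di-tert-butyl-N-methoxy-N,6-dimethyl-5-vinyl-1,3,2-dioxasilinane-4-carboxamide | CON(C)C(=O)[C@H](O[Si]1(C(C)(C)C)C(C)(C)C)[C@H]([C@H](C)O1)C=C | intermediate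
12 | (4R,5S,6S)-2,2-di-tert-butyl-6-methyl-5-vinyl-1,3,2-dioxasilinane-4-carbaldehyde | O=C[C@H](O[Si]1(C(C)(C)C)C(C)(C)C)[C@H]([C@H](C)O1)C=C | intermediate
13 | methyl vinyl ketone | C=CC(C)=O | starting material
14 | (4R,5S,6S)-2,2-di-tert-butyl-6-methyl-5-[(E)-3-oxobut-1-enyl]-1,3,2-dioxasilinane-4-carbaldehyde | O=C[C@H](O[Si]1(C(C)(C)C)C(C)(C)C)[C@H]([C@H](C)O1)/C=C/C(C)=O | intermediate
15 | 2-(trimethylsilyloxy)buta-1,3-diene | C=CC(=C)O[Si](C)(C)C | starting material
16 | β-hydroxy vinyl ketone (3S,4R,5S,1'S; E-enone at C6=C7) | C=CC(=O)C[C@H](O)[C@H](O[Si]1(C(C)(C)C)C(C)(C)C)[C@H]([C@H](C)O1)/C=C/C(C)=O | intermediate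
17 | bridged silyloxydiene enone (cycloaddition precursor; 3S,4R,5S,1'S) | C=CC1=C[C@H](O[Si](C(C)C)(C(C)C)O1)[C@H](O[Si]2(C(C)(C)C)C(C)(C)C)[C@H]([C@H](C)O2)/C=C/C(C)=O | intermediate
18 | trans-hydrindene cycloadduct (C1=C9 bridged silyl enol ether, 7β-acetyl) | O4C=1[C@@H]2[C@H](O[Si]4(C(C)C)C(C)C)[C@H](O[Si]3(C(C)(C)C)C(C)(C)C)[C@H]([C@H](C)O3)[C@H]2[C@H](C(C)=O)CC=1 | intermediate
19 | cycloadduct with 7β-[(S)-2-methyloxiran-2-yl] group | O4C=1[C@@H]2[C@H](O[Si]4(C(C)C)C(C)C)[C@H](O[Si]3(C(C)(C)C)C(C)(C)C)[C@H]([C@H](C)O3)[C@H]2[C@H]([C@@]5(C)CO5)CC=1 | intermediate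
20 | C8=C9 enone with 3β-O-[acetoxy(diisopropyl)silyl] group | O=C1[C@@H]2[C@H](O[Si](C(C)C)(C(C)C)OC(C)=O)[C@H](O[Si]3(C(C)(C)C)C(C)(C)C)[C@H]([C@H](C)O3)[C@H]2[C@H]([C@@]4(C)CO4)C=C1 | intermediate
21 | 3β-hydroxy C8=C9 enone | O=C1[C@@H]2[C@H](O)[C@H](O[Si]3(C(C)(C)C)C(C)(C)C)[C@H]([C@H](C)O3)[C@H]2[C@H]([C@@]4(C)CO4)C=C1 | intermediate
22 | 3β,8α,9α-trihydroxy C1 ketone | O=C1[C@@H]2[C@H](O)[C@H](O[Si]3(C(C)(C)C)C(C)(C)C)[C@H]([C@H](C)O3)[C@H]2[C@H]([C@@]4(C)CO4)[C@@H](O)[C@H]1O | intermediate
23 | 3β,8α,9α-tris(trimethylsilyloxy) C1 ketone | O=C1[C@@H]2[C@H](O[Si](C)(C)C)[C@H](O[Si]3(C(C)(C)C)C(C)(C)C)[C@H]([C@H](C)O3)[C@H]2[C@H]([C@@]4(C)CO4)[C@@H](O[Si](C)(C)C)[C@H]1O[Si](C)(C)C | intermediate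
24 | 3β,8α,9α-tris(trimethylsilyloxy) C1-methylene compound | C=C1[C@@H]2[C@H](O[Si](C)(C)C)[C@H](O[Si]3(C(C)(C)C)C(C)(C)C)[C@H]([C@H](C)O3)[C@H]2[C@H]([C@@]4(C)CO4)[C@@H](O[Si](C)(C)C)[C@H]1O[Si](C)(C)C | intermediate
25 | C1-methylene 3β,8α,9α-triol | C=C1[C@@H]2[C@H](O)[C@H](O[Si]3(C(C)(C)C)C(C)(C)C)[C@H]([C@H](C)O3)[C@H]2[C@H]([C@@]4(C)CO4)[C@@H](O)[C@H]1O | intermediate
26 | (R)-2-methylbutanoic acid | OC(=O)[C@H](C)CC | starting material
27 | 8,9-O-phenylboronate of 25 | C=C1[C@@H]2[C@H](O)[C@H](O[Si]3(C(C)(C)C)C(C)(C)C)[C@H]([C@H](C)O3)[C@H]2[C@H]([C@@]4(C)CO4)[C@@H](OB5c6ccccc6)[C@H]1O5 | intermediate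
28 | 3-O-[(R)-2-methylbutanoyl] 8,9-O-phenylboronate | C=C1[C@@H]2[C@H](OC(=O)[C@H](C)CC)[C@H](O[Si]3(C(C)(C)C)C(C)(C)C)[C@H]([C@H](C)O3)[C@H]2[C@H]([C@@]4(C)CO4)[C@@H](OB5c6ccccc6)[C@H]1O5 | intermediate
29 | 3-O-[(R)-2-methylbutanoyl] 8α,9α-diol | C=C1[C@@H]2[C@H](OC(=O)[C@H](C)CC)[C@H](O[Si]3(C(C)(C)C)C(C)(C)C)[C@H]([C@H](C)O3)[C@H]2[C@H]([C@@]4(C)CO4)[C@@H](O)[C@H]1O | intermediate
30 | 3,8-bis-O-[(R)-2-methylbutanoyl] 9α-ol | C=C1[C@@H]2[C@H](OC(=O)[C@H](C)CC)[C@H](O[Si]3(C(C)(C)C)C(C)(C)C)[C@H]([C@H](C)O3)[C@H]2[C@H]([C@@]4(C)CO4)[C@@H](OC(=O)[C@H](C)CC)[C@H]1O | intermediate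
31 | (E)-3-methylpent-2-enoic acid | OC(=O)/C=C(\C)CC | starting material
32 | 3,8,9-triester with 4,1'-O-di-tert-butylsilylene | C=C1[C@@H]2[C@H](OC(=O)[C@H](C)CC)[C@H](O[Si]3(C(C)(C)C)C(C)(C)C)[C@H]([C@H](C)O3)[C@H]2[C@H]([C@@]4(C)CO4)[C@@H](OC(=O)[C@H](C)CC)[C@H]1OC(=O)/C=C(\C)CC | intermediate
33 | 3,8,9-triester 4β,1'-diol | C=C1[C@@H]2[C@H](OC(=O)[C@H](C)CC)[C@H](O)[C@H]([C@H](C)O)[C@H]2[C@H]([C@@]3(C)CO3)[C@@H](OC(=O)[C@H](C)CC)[C@H]1OC(=O)/C=C(\C)CC | intermediate
34 | CNP0193288.1 | C=C1[C@@H]2[C@H](OC(=O)[C@H](C)CC)[C@H](OC(C)=O)[C@H]([C@H](C)OC(C)=O)[C@H]2[C@H]([C@@]2(C)CO2)[C@@H](OC(=O)[C@H](C)CC)[C@H]1OC(=O)/C=C(\C)CC | target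

Total step count: 23. Longest linear sequence: 23 steps (1 → 34). All other building blocks are purchased.

Steps most likely to fail

Step 13. Material may leak through the cis-fused (exo-acetyl) transition state, or the silylene bridge may be lost by adventitious hydrolysis during prolonged heating. The fallback makes the same two bonds one after the other by a polar double Michael sequence.
- It sets out from 17. Me2AlCl in CH2Cl2 at −78 °C activates the enone.
- The enol-ether carbon C2 closes ring A by a 5-exo Mukaiyama–Michael addition to C6. The aluminium enolate so formed closes ring B by Michael addition of C7 to C8 of the silyl-activated vinyl ketone.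
- Work-up with Bu4NF/AcOH gives the 3β-hydroxy 1-oxo 7-acetyl trans-hydrindane F1, in which the acetyl group can settle in the equatorial position.
- iPr2Si(OTf)2/Et3N, as in step 12, then rebuilds the O3–Si–O–C1 bridge with deprotonation at the unhindered C9 methylene, and the route is rejoined at 18.

Step 18. Methylene transfer to the crowded C1 carbonyl may be slow, which would leave time for titanium-induced opening of the oxirane. The fallback is a two-stage Peterson olefination that sets out from 23.
- Me3SiCH2Li with CeCl3 in THF at −78 °C adds to the ketone without enolising it and without touching the oxirane. This gives the C1 β-hydroxysilane F2; the configuration at C1 is open, and both epimers serve.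
- KH in THF at 0 °C triggers syn-elimination of silanolate.
- The route is rejoined at 24, which is methanolysed to 25 as before.

Step 20. Discrimination between O8–H and O9–H may be poor, because the quaternary oxirane carbon next to C8 slows the equatorial hydroxyl. The fallback replaces kinetic discrimination by tin activation and sets out from 29.
- Bu2SnO in toluene with removal of water gives the 8,9-O-dibutylstannylene acetal F3, in which the equatorial oxygen of a cis-diol is the more nucleophilic.
- (R)-2-methylbutanoyl chloride F4, made from 26 with oxalyl chloride and catalytic DMF, acylates F3 at 0 °C without added base.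
- Aqueous work-up rejoins the route at 30.

Further compounds
F1 | step 13 | 3β-hydroxy 1-oxo 7β-acetyl trans-hydrindane with 4,1'-O-di-tert-butylsilylene | O=C1[C@@H]2[C@H](O)[C@H](O[Si]3(C(C)(C)C)C(C)(C)C)[C@H]([C@H](C)O3)[C@H]2[C@H](C(C)=O)CC1
F2 | step 18 | C1 tertiary alcohol bearing CH2SiMe3 (β-hydroxysilane from 23, C1 configuration open) | OC1(C[Si](C)(C)C)[C@@H]2[C@H](O[Si](C)(C)C)[C@H](O[Si]3(C(C)(C)C)C(C)(C)C)[C@H]([C@H](C)O3)[C@H]2[C@H]([C@@]4(C)CO4)[C@@H](O[Si](C)(C)C)[C@H]1O[Si](C)(C)C
F3 | step 20 | 8,9-O-dibutylstannylene acetal of 29 | C=C1[C@@H]2[C@H](OC(=O)[C@H](C)CC)[C@H](O[Si]3(C(C)(C)C)C(C)(C)C)[C@H]([C@H](C)O3)[C@H]2[C@H]([C@@]4(C)CO4)[C@@H](O[Sn]5(CCCC)CCCC)[C@H]1O5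
F4 | step 20 | (R)-2-methylbutanoyl chloride | ClC(=O)[C@H](C)CC
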